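Assumption: eudesmane numbering (C1–C15) is used for the bicyclic compounds and carried back to the ring carbons of their precursors; the ligand antipode in step 1 is the one that gives the (R)-quaternary centre.

**Retrosynthetic overview**
1. Target ⇐ α-face dihydroxylation of the 4(15)-ene 6β-cinnamate ⇐ Heck arylation of the 6β-acrylate with iodobenzene.
2. 6β-Alcohol ⇐ deconjugative protonation (sets C5) and equatorial hydride delivery (sets C6) on eudesm-4-en-6-one.
3. Key step: ring B is closed last through the C6–C7 bond, by 6-exo cyclisation of the α,β-unsaturated acyl radical of a ring-A enal onto a homoprenyl alkene; the same event creates the isopropyl group and C7.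
4. Enal ⇐ MeLi addition / 1,3-carbonyl transposition of an alkoxymethylene ketone ⇐ formylation of the enolate from a Cu-catalysed asymmetric conjugate addition of homoprenyl-MgBr to 3-methylcyclohexenone (sets C10; ring A is bought).

**Route**

Step 1
Reactants: 1 3-methylcyclohex-2-en-1-one; 2 5-bromo-2-methylpent-2-ene; 3 2,2,2-trifluoroethyl formate
Product: 6 (3R)-2-[(Z)-hydroxymethylidene]-3-methyl-3-(4-methylpent-3-en-1-yl)cyclohexan-1-one, via homoprenylmagnesium bromide 4 (not isolated), via bromomagnesium enolate 5 (not isolated)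
Conditions: 2, Mg, Et2O; then 1, Cu(OTf)2 (3 mol%), chiral NHC from a C2-symmetric imidazolinium salt (4 mol%), Et2O, 0 °C; then 3, THF, −78 → 0 °C; aq NH4Cl
Reagents that add atoms: none
Why: Copper–NHC-catalysed asymmetric conjugate addition of the Grignard reagent creates the C10 quaternary centre under ligand control and leaves a regiodefined magnesium enolate, which the activated formate C-formylates at C5 (crossed Claisen condensation), the released trifluoroethoxide deprotonating the acidic product.

Step 2
Reactants: 6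
Product: 7 (3R)-3-methyl-3-(4-methylpent-3-en-1-yl)-2-[(E)-(propan-2-yloxy)methylidene]cyclohexan-1-one
Conditions: i-PrI, K2CO3, acetone, 50 °C
Reagents that add atoms: 2-iodopropane CC(C)I
Why: O-Alkylation of the vinylogous acid (Williamson ether synthesis) gives a vinylogous ester that accepts 1,2-addition; no stereocentre is formed.

Step 3
Reactants: 7
Product: 9 (6R)-2,6-dimethyl-6-(4-methylpent-3-en-1-yl)cyclohex-1-ene-1-carbaldehyde, via tertiary lithium alkoxide 8 (not isolated)
Conditions: MeLi, Et2O, −78 °C; then 1 M HCl, THF/H2O, 0 °C → rt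
Reagents that add atoms: methyllithium [Li]C; water O
Why: Methyllithium adds 1,2 to the vinylogous ester and dilute acid ionises the tertiary allylic alcohol to an oxocarbenium ion that water captures at the former formyl carbon (1,3-carbonyl transposition of the Stork–Danheiser type), giving the tetrasubstituted enal; the transient carbinol centre is destroyed and C10 is untouched.

Step 4
Reactants: 9
Product: 10 (7S,10R)-eudesm-4-en-6-one
Conditions: t-C12H25SH (30 mol%), 1,1′-azobis(cyclohexanecarbonitrile) (20 mol%, portions), degassed PhCl (0.02 M), 110 °C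
Reagents that add atoms: none
Why: Proposed new method: the thiyl radical abstracts the formyl hydrogen (polarity-reversal catalysis), the α,β-unsaturated acyl radical cannot lose CO and closes 6-exo-trig onto the CH end of the trisubstituted alkene, and the tertiary C11 radical takes hydrogen from the thiol to give the isopropyl group; C7 is set by a chair-like transition state with the alkene pseudo-equatorial (cis to the axial C10 methyl) and stays epimerisable to that equatorial form next to the new ketone; closest known reaction types are the thiol-catalysed acyl-radical cyclisation of saturated alkenals (radical hydroacylation) and tin-hydride cyclisations of α,β-unsaturated acyl radicals from selenoesters.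

Step 5
Reactants: 10
Product: 13 (5S,6R,7S,10R)-eudesm-4(15)-en-6-ol, via exocyclic lithium dienolate 11 (not isolated), via deconjugated enone 12 (not isolated)
Conditions: LDA (1.2 equiv), THF/DMPU, −78 °C; AcOH (1.2 equiv), −78 °C; then L-Selectride (2.5 equiv), −78 → −40 °C; aq NH4Cl
Reagents that add atoms: none
Why: Kinetic γ-deprotonation takes a hydrogen from the C15 methyl, the only γ-position held cis to the carbonyl (the α′-hydrogen at C7 is tertiary and screened by isopropyl); kinetic α-protonation of the dienolate (deconjugative protonation) from the face anti to the angular methyl sets 5α-H, and L-Selectride then attacks C6 from the equatorial α-side because the β-face is blocked by the syn-axial C10 methyl, giving the axial 6β-alcohol (as menthone gives neomenthol).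

Step 6
Reactants: 13; 14 acryloyl chloride
Product: 15 (5S,6R,7S,10R)-eudesm-4(15)-en-6-yl prop-2-enoate
Conditions: Et3N, DMAP (10 mol%), CH2Cl2, 0 °C → rt
Reagents that add atoms: none
Why: DMAP-catalysed acylation (nucleophilic catalysis) of the hindered axial alcohol with a small acid chloride; only the O–H bond is broken, so C6 keeps its configuration.

Step 7
Reactants: 15; 16 iodobenzene
Product: 17 (5S,6R,7S,10R)-eudesm-4(15)-en-6-yl (E)-3-phenylprop-2-enoate
Conditions: Pd(OAc)2 (5 mol%), K2CO3, Bu4NBr, DMF, 80 °C
Reagents that add atoms: none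
Why: Mizoroki–Heck arylation of the acrylate; syn insertion and syn β-hydride elimination give only the E cinnamate, and the hindered 1,1-disubstituted exocyclic alkene does not compete.

Step 8
Reactants: 17
Product: 18 (4R,5S,6R,7S,10R)-4,15-dihydroxyeudesman-6-yl (E)-3-phenylprop-2-enoate
Conditions: OsO4 (2 mol%), NMO (1.2 equiv), acetone/H2O 5:1, 0 °C → rt, stopped at full conversion of 17
Reagents that add atoms: osmium tetroxide O=[Os](=O)(=O)=O; N-methylmorpholine N-oxide C[N+]1([O-])CCOCC1; water O
Why: Upjohn dihydroxylation: OsO4 reacts faster with the electron-rich 1,1-disubstituted alkene than with the conjugated ester and adds from the open α-face (equatorial attack; the β-face is screened by the axial C10 methyl and the 6β-ester), giving the equatorial 4α-OH and the axial 15-CH2OH.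

**Compound list**
1 | 3-methylcyclohex-2-en-1-one | CC1=CC(=O)CCC1 | starting material
2 | 5-bromo-2-methylpent-2-ene | CC(C)=CCCBr | starting material
3 | 2,2,2-trifluoroethyl formate | O=COCC(F)(F)F | starting material
4 | (4-methylpent-3-en-1-yl)magnesium bromide | CC(C)=CCC[Mg]Br | intermediate
5 | bromomagnesium (3R)-3-methyl-3-(4-methylpent-3-en-1-yl)cyclohex-1-en-1-olate | CC(C)=CCC[C@@]1(C)CCCC(O[Mg]Br)=C1 | intermediate
6 | (3R)-2-[(Z)-hydroxymethylidene]-3-methyl-3-(4-methylpent-3-en-1-yl)cyclohexan-1-one (enol form of the 2-formyl ketone) | CC(C)=CCC[C@@]1(C)CCCC(=O)/C1=C\O | intermediate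
7 | (3R)-3-methyl-3-(4-methylpent-3-en-1-yl)-2-[(E)-(propan-2-yloxy)methylidene]cyclohexan-1-one | CC(C)=CCC[C@@]1(C)CCCC(=O)/C1=C/OC(C)C | intermediate
8 | lithium (3R)-1,3-dimethyl-3-(4-methylpent-3-en-1-yl)-2-[(E)-(propan-2-yloxy)methylidene]cyclohexan-1-olate (both C1 epimers) | CC(C)=CCC[C@@]1(C)CCCC(C)(O[Li])/C1=C/OC(C)C | intermediate
9 | (6R)-2,6-dimethyl-6-(4-methylpent-3-en-1-yl)cyclohex-1-ene-1-carbaldehyde | CC(C)=CCC[C@@]1(C)CCCC(C)=C1C=O | intermediate
10 | (7S,10R)-eudesm-4-en-6-one = (2S,4aR)-4a,8-dimethyl-2-(propan-2-yl)-3,4,4a,5,6,7-hexahydronaphthalen-1(2H)-one (10β-Me; 7β-iPr) | CC(C)[C@@H]1CC[C@@]2(C)CCCC(C)=C2C1=O | intermediate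
11 | lithium (7S,10R)-eudesma-4(15),5-dien-6-olate | CC(C)[C@@H]1CC[C@@]2(C)CCCC(=C)C2=C1O[Li] | intermediate
12 | (5S,7S,10R)-eudesm-4(15)-en-6-one (trans-decalin; 5α-H) | CC(C)[C@@H]1CC[C@@]2(C)CCCC(=C)[C@@H]2C1=O | intermediate
13 | (5S,6R,7S,10R)-eudesm-4(15)-en-6-ol (6β-OH axial; 7β-iPr equatorial) | CC(C)[C@@H]1CC[C@@]2(C)CCCC(=C)[C@@H]2[C@@H]1O | intermediate
14 | acryloyl chloride | C=CC(=O)Cl | starting material
15 | (5S,6R,7S,10R)-eudesm-4(15)-en-6-yl prop-2-enoate | CC(C)[C@@H]1CC[C@@]2(C)CCCC(=C)[C@@H]2[C@@H]1OC(=O)C=C | intermediate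
16 | iodobenzene | Ic1ccccc1 | starting material
17 | (5S,6R,7S,10R)-eudesm-4(15)-en-6-yl (E)-3-phenylprop-2-enoate | CC(C)[C@@H]1CC[C@@]2(C)CCCC(=C)[C@@H]2[C@@H]1OC(=O)/C=C/c1ccccc1 | intermediate
18 | (4R,5S,6R,7S,10R)-4,15-dihydroxyeudesman-6-yl (E)-3-phenylprop-2-enoate (4α-OH; 4β-CH2OH; 5α-H; 6β-O-cinnamoyl; 7β-iPr; 10β-Me) | CC(C)[C@@H]1CC[C@@]2(C)CCC[C@](O)(CO)[C@@H]2[C@@H]1OC(=O)/C=C/c1ccccc1 | target

**Totals**
Total step count: 8. Longest linear sequence: 8 steps (1 → 18).

**Steps most likely to fail**

Step 4. Hydrogen abstraction from a conjugated enal by a thiyl radical is not established, and thiol–ene addition to the side-chain alkene may compete. The fallback generates the same acyl radical from a selenoester with tin hydride. It sets out from 9: Pinnick oxidation (NaClO2, NaH2PO4, 2-methyl-2-butene) gives (6R)-2,6-dimethyl-6-(4-methylpent-3-en-1-yl)cyclohex-1-ene-1-carboxylic acid F1. PhSeSePh/PBu3 converts it into Se-phenyl (6R)-2,6-dimethyl-6-(4-methylpent-3-en-1-yl)cyclohex-1-ene-1-carboselenoate F2. Slow addition of Bu3SnH/AIBN in benzene at 80 °C gives the acyl radical by abstraction of the selenium group and the same 6-exo closure, and the sequence comes back to the route at 10.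

Step 5. LDA may remove the α′-hydrogen at C7 instead of a C15 hydrogen, which returns 10 and leads to reduction of the conjugated enone. The fallback is a photochemical deconjugation. It sets out from 10: irradiation at about 350 nm in MeCN with catalytic imidazole lets the excited carbonyl abstract a C15 hydrogen through a six-membered transition state (only the methyl cis to the carbonyl can reach it). This gives the dienol (7S,10R)-eudesma-4(15),5-dien-6-ol F3, which the weak base ketonises by α-protonation to 12, now isolated. A separate L-Selectride reduction at −78 °C comes back to the route at 13.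

Step 8. The cinnamate double bond may be dihydroxylated alongside the exocyclic alkene. The fallback installs the diol before the unsaturated ester and masks it. It sets out from 13: OsO4/NMO gives (4R,5S,6R,7S,10R)-eudesmane-4,6,15-triol F4. 2,2-Dimethoxypropane/PPTS gives the acetonide (4R,5S,6R,7S,10R)-4,15-O-isopropylideneeudesmane-4,6,15-triol F5. Acryloyl chloride/Et3N/DMAP gives (4R,5S,6R,7S,10R)-4,15-O-isopropylidene-4,15-dihydroxyeudesman-6-yl prop-2-enoate F6. Heck arylation with 16 gives (4R,5S,6R,7S,10R)-4,15-O-isopropylidene-4,15-dihydroxyeudesman-6-yl (E)-3-phenylprop-2-enoate F7. Aqueous 80% AcOH removes the acetonide and the sequence comes back to the route at 18.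

**Further compounds**
F1 | step 4 | (6R)-2,6-dimethyl-6-(4-methylpent-3-en-1-yl)cyclohex-1-ene-1-carboxylic acid | CC(C)=CCC[C@@]1(C)CCCC(C)=C1C(=O)O
F2 | step 4 | Se-phenyl (6R)-2,6-dimethyl-6-(4-methylpent-3-en-1-yl)cyclohex-1-ene-1-carboselenoate | CC(C)=CCC[C@@]1(C)CCCC(C)=C1C(=O)[Se]c1ccccc1
F3 | step 5 | (7S,10R)-eudesma-4(15),5-dien-6-ol | CC(C)[C@@H]1CC[C@@]2(C)CCCC(=C)C2=C1O
F4 | step 8 | (4R,5S,6R,7S,10R)-eudesmane-4,6,15-triol | CC(C)[C@@H]1CC[C@@]2(C)CCC[C@](O)(CO)[C@@H]2[C@@H]1O
F5 | step 8 | (4R,5S,6R,7S,10R)-4,15-O-isopropylideneeudesmane-4,6,15-triol | CC(C)[C@@H]1CC[C@@]2(C)CCC[C@]3(COC(C)(C)O3)[C@@H]2[C@@H]1O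
F6 | step 8 | (4R,5S,6R,7S,10R)-4,15-O-isopropylidene-4,15-dihydroxyeudesman-6-yl prop-2-enoate | CC(C)[C@@H]1CC[C@@]2(C)CCC[C@]3(COC(C)(C)O3)[C@@H]2[C@@H]1OC(=O)C=C
F7 | step 8 | (4R,5S,6R,7S,10R)-4,15-O-isopropylidene-4,15-dihydroxyeudesman-6-yl (E)-3-phenylprop-2-enoate | CC(C)[C@@H]1CC[C@@]2(C)CCC[C@]3(COC(C)(C)O3)[C@@H]2[C@@H]1OC(=O)/C=C/c1ccccc1
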